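**Assumption:** cembrane numbering is used for locants (C1 = lactone β‑CH; C2; C3‑OH; C4(Me = C18)–O–C7 oxolane; C8=C19H2; C9–C11; C12(Me = C20); C13‑OH; C14–O lactone; C15=C17H2; C16 = C=O). The SMILES is read as 1S,3R,4S,7R,12S,13R,14R.

## Retrosynthetic overview

1. Last step: the C1–C14 bond, the 14‑membered carbocycle and the cis‑γ‑lactone are formed together by an indium‑catalysed electroreductive Barbier ring closure of an unprotected (Z)‑2‑(bromomethyl)enoate / α‑hydroxy aldehyde; C13‑OH controls C14 and C1.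
2. C15–C17 come from a Morita–Baylis–Hillman homologation at C1; C9–C10 comes from a Cu‑catalysed allyl–alkyl union of a West allylic chloride (C1–C9) with an East alkylborane (C10–C14).
3. West: the cis‑oxolane is made by osmium oxidative cyclisation of a (3R,4S)‑diol onto a prenyl alkene (C4 sets C7). The diol comes from (R)‑α‑hydroxy‑γ‑butyrolactone, homoprenyl‑lithium and chelation‑controlled MeMgBr (C3 sets C4).
4. East: (R)‑β‑hydroxy‑γ‑butyrolactone, trans‑selective dianion methylation (C13 sets C12), lactol, Wittig methylenation.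
5. Ring order: oxolane first (step 3); carbocycle and lactone together last (step 17).

## Route

### West fragment (C1–C9, C18, C19)

**Step 1**
Reactants: **1** (R)‑α‑hydroxy‑γ‑butyrolactone; **2** 5‑bromo‑2‑methylpent‑2‑ene
Product: **3** (3R)‑1,3‑dihydroxy‑8‑methylnon‑7‑en‑4‑one (isolated mainly as its cyclic hemiketal)
Conditions: 2, Li wire (1% Na), Et2O, 0 °C → homoprenyl‑Li (2.2 equiv); then 1, THF, −78 °C; aq NH4Cl
Reagents that add atoms: none
Why: Mono‑addition of an organolithium to a γ‑lactone (acyl substitution): the first equivalent forms the C3 alkoxide, the second adds once because the tetrahedral lactol dialkoxide is stable at −78 °C; C3 is untouched.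

**Step 2**
Reactants: **3**
Product: **4** (3R,4S)‑4,8‑dimethylnon‑7‑ene‑1,3,4‑triol
Conditions: MeMgBr (5 equiv), CH2Cl2–Et2O, −78 → 0 °C
Reagents that add atoms: methylmagnesium bromide, C[Mg]Br
Why: Cram‑chelate Grignard addition: Mg bridges the C3 alkoxide and the C4 ketone in a five‑membered chelate and methyl attacks the face syn to C3–H, giving the 3,4‑anti (4S) tertiary alcohol.

**Step 3**
Reactants: **4**
Product: **5** (1R)‑1‑[(2S,5R)‑5‑(2‑hydroxypropan‑2‑yl)‑2‑methyloxolan‑2‑yl]propane‑1,3‑diol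
Conditions: K2OsO4·2H2O (5 mol %), pyridine N‑oxide (3 equiv), citric acid, Cu(OTf)2, MeCN–pH 6.5 buffer, 60 °C
Reagents that add atoms: pyridine N‑oxide (oxygen source via Os=O), [O-][n+]1ccccc1
Why: Donohoe‑type osmium oxidative cyclisation of a 5,6‑dihydroxyalkene: the Os(VI) ester of the C3/C4 diol adds the C4 oxygen and an oxo ligand suprafacially across C7=C8, so C3 and C8 are necessarily cis on the new oxolane, which fixes C7 as R from C4.

**Step 4**
Reactants: **5**
Product: **6** 1,3‑bis‑O‑triethylsilyl ether of 5 (tertiary C8‑OH free)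
Conditions: TESCl (2.3 equiv), imidazole, DMF, 0 °C
Reagents that add atoms: chlorotriethylsilane, CC[Si](Cl)(CC)CC
Why: Silyl ether formation: the primary and secondary hydroxyls are silylated and the hindered tertiary carbinol is not.

**Step 5**
Reactants: **6**
Product: **7** (2S,5R)‑2‑[(1R)‑1,3‑bis(triethylsilyloxy)propyl]‑2‑methyl‑5‑(prop‑1‑en‑2‑yl)oxolane
Conditions: Burgess reagent (1.5 equiv), toluene, 70 °C
Reagents that add atoms: none
Why: Burgess syn‑elimination (Ei) of the tertiary alcohol: six methyl hydrogens against one hindered C7–H give the isopropenyl group, and C7 is not affected.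

**Step 6**
Reactants: **7**
Product: **8** (2S,5R)‑2‑[(1R)‑1,3‑bis(triethylsilyloxy)propyl]‑5‑(3‑chloroprop‑1‑en‑2‑yl)‑2‑methyloxolane
Conditions: Ca(OCl)2, CO2 (dry ice), CH2Cl2–H2O, 0 °C
Reagents that add atoms: calcium hypochlorite, [Ca+2].[O-]Cl.[O-]Cl
Why: Ene‑type allylic chlorination with HOCl: chlorine adds to the terminal CH2 and a methyl proton is lost, giving the 2‑(chloromethyl)allyl unit (C8=C19, C9–Cl).

### East fragment (C10–C14, C20)

**Step 7**
Reactants: **9** (R)‑β‑hydroxy‑γ‑butyrolactone [(R)‑4‑hydroxyoxolan‑2‑one]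
Product: **10** (3R,4R)‑4‑hydroxy‑3‑methyloxolan‑2‑one (trans)
Conditions: LDA (2.3 equiv), THF, −78 → −40 °C; MeI, −78 → −45 °C
Reagents that add atoms: iodomethane, CI
Why: Fráter–Seebach‑type dianion alkylation: MeI approaches the lactone enolate anti to the adjacent alkoxide, giving the trans product, which is the 12,13‑syn relationship of the target (C12 set from C13).

**Step 8**
Reactants: **10**
Product: **11** (3R,4R)‑3‑methyloxolane‑2,4‑diol (lactol, anomeric mixture)
Conditions: DIBAL‑H (2.2 equiv), CH2Cl2, −78 °C; Rochelle salt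
Reagents that add atoms: none
Why: DIBAL half‑reduction of a lactone stops at the lactol because the aluminium hemiacetal is stable at −78 °C.

**Step 9**
Reactants: **11**
Product: **12** (2R,3S)‑3‑methylpent‑4‑ene‑1,2‑diol
Conditions: Ph3PCH3Br (3.5 equiv), KOtBu, THF, 0 °C → rt
Reagents that add atoms: methylenetriphenylphosphorane, C=P(c1ccccc1)(c1ccccc1)c1ccccc1
Why: Wittig methylenation of the open hydroxy‑aldehyde form of the lactol; run cold with excess ylide so that the α‑methyl centre (C12) is not epimerised.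

**Step 10**
Reactants: **12**
Product: **13** (4R)‑4‑[(2S)‑but‑3‑en‑2‑yl]‑2,2‑dimethyl‑1,3‑dioxolane
Conditions: 2,2‑dimethoxypropane, PPTS (cat.), CH2Cl2, rt
Reagents that add atoms: 2,2‑dimethoxypropane, COC(C)(C)OC
Why: Acetonide formation on the terminal 1,2‑diol masks both hydroxyls for the borane chemistry.

### Union and endgame

**Step 11**
Reactants: **13**; **8**
Product: **14** (2S,5R)‑2‑[(1R)‑1,3‑bis(triethylsilyloxy)propyl]‑5‑{(6S)‑6‑[(4R)‑2,2‑dimethyl‑1,3‑dioxolan‑4‑yl]hept‑1‑en‑2‑yl}‑2‑methyloxolane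
Conditions: 13 (1.3 equiv), 9‑BBN, THF, rt → 60 °C; then 8, CuOAc (10 mol %), t‑BuOK (1.3 equiv), THF, 60 °C
Reagents that add atoms: none
Why: Anti‑Markovnikov hydroboration followed by Cu‑catalysed allyl–alkyl coupling of the alkyl‑9‑BBN with the allylic chloride forms C9–C10; the allyl unit is 2‑substituted with two CH2 termini, so SN2 and SN2′ give the same product and no stereocentre is touched.

**Step 12**
Reactants: **14**
Product: **15** (3R)‑3‑[(2S,5R)‑5‑{(6S)‑6‑[(4R)‑2,2‑dimethyl‑1,3‑dioxolan‑4‑yl]hept‑1‑en‑2‑yl}‑2‑methyloxolan‑2‑yl]‑3‑(triethylsilyloxy)propanal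
Conditions: (COCl)2 (4 equiv), DMSO (8 equiv), CH2Cl2, −78 → −30 °C; Et3N
Reagents that add atoms: none
Why: Swern oxidation with in situ cleavage of the primary TES ether: the secondary TES ether and the acetonide survive, so the C1 aldehyde is obtained without a separate deprotection.

**Step 13**
Reactants: **15**; **16** methyl acrylate
Product: **17** methyl (5R)‑3‑hydroxy‑2‑methylidene‑5‑[oxolanyl as in 15]‑5‑(triethylsilyloxy)pentanoate (C1 carbinol epimers)
Conditions: 16 (10 equiv, neat), quinuclidine (0.5 equiv), MeOH (1 equiv), rt, 48 h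
Reagents that add atoms: none (16 is a reactant)
Why: Morita–Baylis–Hillman reaction brings in C15–C17; the new carbinol stereocentre is removed in the next step.

**Step 14**
Reactants: **17**
Product: **18** methyl (2Z,5R)‑2‑(bromomethyl)‑5‑[oxolanyl as in 15]‑5‑(triethylsilyloxy)pent‑2‑enoate
Conditions: NBS (1.3 equiv), Me2S (1.5 equiv), CH2Cl2, 0 °C → rt
Reagents that add atoms: N‑bromosuccinimide, O=C1CCC(=O)N1Br
Why: Corey–Kim‑type bromination with allylic transposition (SN2′) gives the thermodynamic (Z)‑2‑(bromomethyl)enoate, with the C2 chain cis to CH2Br.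

**Step 15**
Reactants: **18**
Product: **19** methyl (2Z,5R)‑2‑(bromomethyl)‑5‑hydroxy‑5‑{(2S,5R)‑5‑[(6S,7R)‑7,8‑dihydroxy‑6‑methyloct‑1‑en‑2‑yl]‑2‑methyloxolan‑2‑yl}pent‑2‑enoate
Conditions: TFA–THF–H2O (1:4:1), 0 °C → rt
Reagents that add atoms: none
Why: Acid hydrolysis removes the TES ether and the acetonide in one operation; the primary allylic bromide and the enoate tolerate dilute aqueous acid.

**Step 16**
Reactants: **19**
Product: **20** methyl (2Z,5R)‑2‑(bromomethyl)‑5‑hydroxy‑5‑{(2S,5R)‑5‑[(6S,7R)‑7‑hydroxy‑6‑methyl‑8‑oxooct‑1‑en‑2‑yl]‑2‑methyloxolan‑2‑yl}pent‑2‑enoate (used crude)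
Conditions: TEMPO (20 mol %), PhI(OAc)2 (1.1 equiv), CH2Cl2, 0 °C → rt
Reagents that add atoms: none
Why: Aminoxyl‑catalysed (TEMPO/BAIB) oxidation is selective for the primary C14‑OH over the two secondary hydroxyls and gives the α‑hydroxy aldehyde.

**Step 17**
Reactants: **20**
Product: **21** Uprolide D
Conditions: InBr3 (20 mol %), LiBr (0.1 M), THF–H2O (4:1), undivided cell, Al sacrificial anode, RVC cathode, −0.9 V vs Ag/AgCl (about 2.2 F mol⁻¹), 20 added by syringe pump over 10 h (≤1 mM), rt; then 1 M HCl, 1 h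
Reagents that add atoms: none (two electrons; bromide and MeOH are lost)
Why: Proposed new method: indium‑catalysed electroreductive Barbier macro‑annulation — In(III) is reduced at the cathode to low‑valent indium at a potential well positive of direct reduction of the allylic bromide, aldehyde or enoate; it inserts into the allylic C–Br bond, and the (Z)‑γ‑substituted allylindium adds through C1 (SE2′) to the aldehyde, which is held in a Cram chelate by the free C13‑OH, via a chair transition state (C13 gives 14R, 13,14‑syn; the Z geometry gives 1,14‑syn, i.e. 1S and the cis‑lactone). Catalyst turnover keeps the allylindium concentration low (built‑in high dilution), and the alkoxide lactonises onto the ester; the closest known reactions are stoichiometric In(0) aqueous Barbier lactone annulations and In‑catalysed electroreductive intermolecular allylations with a sacrificial anode.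

## Compound list

1 | (R)‑α‑hydroxy‑γ‑butyrolactone [(R)‑3‑hydroxyoxolan‑2‑one] | O[C@@H]1CCOC1=O | starting material
2 | 5‑bromo‑2‑methylpent‑2‑ene | CC(C)=CCCBr | starting material
3 | (3R)‑1,3‑dihydroxy‑8‑methylnon‑7‑en‑4‑one (hemiketal form in equilibrium) | OCC[C@@H](O)C(=O)CCC=C(C)C | intermediate
4 | (3R,4S)‑4,8‑dimethylnon‑7‑ene‑1,3,4‑triol | OCC[C@@H](O)[C@@](C)(O)CCC=C(C)C | intermediate
5 | (1R)‑1‑[(2S,5R)‑5‑(2‑hydroxypropan‑2‑yl)‑2‑methyloxolan‑2‑yl]propane‑1,3‑diol | OCC[C@@H](O)[C@]1(C)CC[C@H](C(C)(C)O)O1 | intermediate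
6 | 1,3‑bis‑O‑TES ether of 5 | CC[Si](CC)(CC)OCC[C@@H](O[Si](CC)(CC)CC)[C@]1(C)CC[C@H](C(C)(C)O)O1 | intermediate
7 | (2S,5R)‑2‑[(1R)‑1,3‑bis(triethylsilyloxy)propyl]‑2‑methyl‑5‑(prop‑1‑en‑2‑yl)oxolane | CC[Si](CC)(CC)OCC[C@@H](O[Si](CC)(CC)CC)[C@]1(C)CC[C@H](C(C)=C)O1 | intermediate
8 | (2S,5R)‑2‑[(1R)‑1,3‑bis(triethylsilyloxy)propyl]‑5‑(3‑chloroprop‑1‑en‑2‑yl)‑2‑methyloxolane | CC[Si](CC)(CC)OCC[C@@H](O[Si](CC)(CC)CC)[C@]1(C)CC[C@H](C(=C)CCl)O1 | intermediate
9 | (R)‑β‑hydroxy‑γ‑butyrolactone [(R)‑4‑hydroxyoxolan‑2‑one] | O[C@H]1COC(=O)C1 | starting material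
10 | (3R,4R)‑4‑hydroxy‑3‑methyloxolan‑2‑one | O=C1[C@H](C)[C@@H](O)CO1 | intermediate
11 | (3R,4R)‑3‑methyloxolane‑2,4‑diol | OC1[C@H](C)[C@@H](O)CO1 | intermediate
12 | (2R,3S)‑3‑methylpent‑4‑ene‑1,2‑diol | C=C[C@H](C)[C@@H](O)CO | intermediate
13 | (4R)‑4‑[(2S)‑but‑3‑en‑2‑yl]‑2,2‑dimethyl‑1,3‑dioxolane | C=C[C@H](C)[C@@H]1COC(C)(C)O1 | intermediate
14 | (2S,5R)‑2‑[(1R)‑1,3‑bis(triethylsilyloxy)propyl]‑5‑{(6S)‑6‑[(4R)‑2,2‑dimethyl‑1,3‑dioxolan‑4‑yl]hept‑1‑en‑2‑yl}‑2‑methyloxolane | CC[Si](CC)(CC)OCC[C@@H](O[Si](CC)(CC)CC)[C@]1(C)CC[C@H](C(=C)CCC[C@H](C)[C@@H]2COC(C)(C)O2)O1 | intermediate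
15 | C1 aldehyde: (3R)‑3‑[oxolanyl of 14]‑3‑(triethylsilyloxy)propanal | O=CC[C@@H](O[Si](CC)(CC)CC)[C@]1(C)CC[C@H](C(=C)CCC[C@H](C)[C@@H]2COC(C)(C)O2)O1 | intermediate
16 | methyl acrylate | C=CC(=O)OC | starting material
17 | MBH adduct (C1 epimers) | COC(=O)C(=C)C(O)C[C@@H](O[Si](CC)(CC)CC)[C@]1(C)CC[C@H](C(=C)CCC[C@H](C)[C@@H]2COC(C)(C)O2)O1 | intermediate
18 | (Z)‑2‑(bromomethyl)enoate, 3‑O‑TES, 13,14‑acetonide | COC(=O)/C(CBr)=C/C[C@@H](O[Si](CC)(CC)CC)[C@]1(C)CC[C@H](C(=C)CCC[C@H](C)[C@@H]2COC(C)(C)O2)O1 | intermediate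
19 | (Z)‑bromo‑enoate 3,13,14‑triol | COC(=O)/C(CBr)=C/C[C@@H](O)[C@]1(C)CC[C@H](C(=C)CCC[C@H](C)[C@@H](O)CO)O1 | intermediate
20 | (Z)‑bromo‑enoate 3,13‑diol 14‑aldehyde (seco precursor) | COC(=O)/C(CBr)=C/C[C@@H](O)[C@]1(C)CC[C@H](C(=C)CCC[C@H](C)[C@@H](O)C=O)O1 | intermediate
21 | Uprolide D [(1S,3R,4S,7R,12S,13R,14R)‑3,13‑dihydroxy‑4,7‑epoxycembra‑8(19),15(17)‑dien‑16,14‑olide] | C=C1CCC[C@H](C)[C@@H](O)[C@@H]2OC(=O)C(=C)[C@@H]2C[C@@H](O)[C@]2(C)CC[C@H]1O2 | target

## Totals

- Total steps: 17 (West 6, East 4, union 1, endgame 6).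
- Longest linear sequence: 13 steps (steps 1–6, then 11–17, from lactone 1).

## Three steps most likely to fail

1. **Step 17 (proposed new electro‑Barbier macro‑annulation).** Risks are low turnover of electrogenerated indium, competing proton reduction, and loss of chelate control in the macrocyclic transition state. Fallback (known chemistry): replace the electrocatalytic cycle with a stoichiometric‑metal Barbier annulation of 20 — indium powder in THF–H2O under syringe‑pump high dilution. This is the established aqueous In(0) route to cis‑fused α‑methylene‑γ‑butyrolactones on medium and large rings, and it uses the same chelation and chair arguments for C14 and C1.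

2. **Step 3 (osmium oxidative cyclisation on the free triol).** Risks are interference by the primary C1‑OH, acid‑promoted prenyl cyclisation, and plain dihydroxylation. Fallback (different ring construction): buy C7 instead of inducing it. Build C5–C8 from (S)‑α‑hydroxy‑γ‑butyrolactone (the enantiomer of 1), set C4 as in step 2, then close the oxolane by intramolecular Williamson displacement of a C7 mesylate by the C4 tertiary alkoxide (SN2, inversion).

3. **Step 13 (Morita–Baylis–Hillman on the β‑silyloxy aldehyde).** Risks are slow conversion and β‑elimination of the silyloxy group under amine catalysis. Fallback (pre‑formed nucleophile instead of amine catalysis): vinylalumination — generate [α‑(methoxycarbonyl)vinyl]diisobutylaluminium from methyl propiolate and DIBAL‑H/NMO and add it to 15 at 0 °C to give the same adduct 17.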